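**The reading.** At 1.5 h each flask is read for first product, and that amount is a balance: it is made from substrate and may be lost onward.

| flask | substrate | coupling partner | remark | time |
|---|---|---|---|---|
| eta | 0.11 M | 0.099 M | run made earlier |  |
| birch | 0.099 M | 0.0990 M |  | 1.5 h |
| maple | 0.025 M | 0.400 M |  | 1.5 h |
| alder | 0.025 M | 0.150 M |  | 1.5 h |
| larch | 0.099 M | 0.0600 M |  | 1.5 h |

eta run (percent of the substrate charged)

| time / min | first product / % | substrate / % |
|---|---|---|
| 4.00 | 6.5 | 92.8 |
| 8.00 | 12.1 | 87.5 |
| 12.0 | 16.8 | 84.6 |
| 20.0 | 23.7 | 76.4 |
| 30.0 | 31.4 | 67.6 |
| 50.0 | 42.4 | 56.5 |

(standard deviation of a reading: 1 percentage point)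

1. ranking by amount of first product, in percent of the substrate charged, from high to low, at 1.5 h (birch / maple / alder / larch)
2. the same order at 5.0 min (birch / maple / alder / larch)
3. the amount of first product, in percent of the substrate charged of the flask you put first, at 1.5 h
4. the amount of first product, in percent of the substrate charged of the flask you put last, at 1.5 h



**Two rates.** I assumed that first product forms and is lost by steps both first order in coupling partner, which the eta run cannot test. The loss rate over the gain rate is then s[first product]/[substrate], with s the selectivity factor, the loss constant over the gain constant. [coupling partner] cancels, and the ratio climbs as substrate falls. Under that assumption, with a the fraction of substrate left, first product is (a^s − a)/(1 − s) of the charge.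

**Reading s.** At 50.0 min the two readings of the eta run summed 1.1 percentage points short of the charge, and that sum carried a scatter of 1.4 points, so the readings left open an eta run without loss. For small s the shortfall is s(−ln a − 1 + a), which gave s as 0.0809. Adding one standard deviation of that sum gave 0.185, my selectivity ceiling, a reading and not a strict bound. The same reading gave a rate constant of 0.163 M⁻¹ min⁻¹.

**The bracket.** For alder, partner held at its charge left a at 11.1%, so with no loss first product stood at most near 88.9%. Letting partner fall one for one with substrate raised a to 13.7%, which tightened the top to 86.3%. The ceiling at that a gave the floor, 68.1%, and the read s gave my estimate, 77.7%. For maple, a of 0.388% spanned 43.5% to 99.6%, so its place stayed open. At 5.0 min I ranked by partner charge, maple holding more than the others.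

**The forecast.** It gave alder > maple > birch > larch at 1.5 h and maple > alder > birch > larch at 5.0 min, with 80% on top and 39% at the bottom. In its words: “I lean towards alder first.” Its top, for alder, lay inside my alder bracket, higher than my estimate.

**The result.** The simulation gave alder > birch > maple > larch at 1.5 h and maple > alder > birch > larch at 5.0 min, with alder at 70.9% and larch at 38.4%. Alder stood lower than both my estimate and the forecast.

    coupling partner + first product → double product (k = 4.30 × 10⁻⁴ M⁻¹ s⁻¹)
    coupling partner + double product → tris adduct (k = 0.00350 M⁻¹ s⁻¹)
    coupling partner + tris adduct → tetra adduct (k = 0.00140 M⁻¹ s⁻¹)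
    substrate + coupling partner → first product (k = 0.00280 M⁻¹ s⁻¹)

**Neighbour flask.** On the substrate alder really kept, 13.4%, the ceiling gives 68.2% and no loss gives 86.6%, around its 70.9%. The neighbour is a flask like larch but charged with 0.025 M of substrate, which puts 2.40 equiv of coupling partner against it. It kept 45.8% of its substrate at 1.50 h, so the same rule brackets first product between 50.0% and 54.2%. That flask held 50.7%.

The earlier runs and the new flask are simulated with made-up constants, noise included.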